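**Retrosynthetic overview**
1. Locants: ring C1 (quaternary; CH3 and side chain C1′–C12′) – C2 (CHCH3) – C3 – C4 – C5 (=C7(CH3)–C8H2OH) – C6 (H; arm C9–C10–C11H2OH). With these locants the target is 1R,2R,6S, C5=C7 Z, 3′E, 6′E, 8′S.
2. Feature used: C2 and C5 are para ring carbons that each carry a carbon substituent (a latent cyclohexane-1,4-dione), and the adjacent C1 and C6 each carry a CH2 (C1′, C9). Joining these two CH2 groups through C2′ and C10 gives a temporary cyclohexene, so ring A is 2-methoxy-5-methylbenzoquinone and the temporary ring B is a 2-silyloxybutadiene.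
3. Disconnections, backwards: C10=C11 (Wittig) and lactone reduction; C5′–C6′ (allyl–alkenyl coupling, alkenyl iodide from (S)-citronellal); C2′–C3′ (alkyl–alkenyl Negishi); C2–CH3 (methylenation, hydrogen-atom-transfer hydrogenation); C5=C7 (tethered Horner–Wadsworth–Emmons closure of a seven-membered lactone, which fixes the alkene geometry); enol-ether ozonolysis; Diels–Alder.
4. Ring order: ring A is the quinone ring. Ring B forms in step 2 and is cut in step 5, where a temporary γ-lactone tells the two arms apart. The seven-membered lactone forms in step 10 and is opened in step 25.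

Key step: step 2

Remark: the carbinol centres that step 5 creates at C2 and C5 (and the phosphonate α-carbon of 13 and 14) are carried as epimer mixtures and drawn without configuration, because step 9 and step 10 remove them.

**Step 1**
Reactants: 1 methyl vinyl ketone
Product: 2 2-(triisopropylsilyloxy)buta-1,3-diene
Conditions: i-Pr3SiOTf, Et3N, Et2O, 0 → 23 °C
Reagents that add atoms: triisopropylsilyl trifluoromethanesulfonate, CC(C)[Si](OS(=O)(=O)C(F)(F)F)(C(C)C)C(C)C
Why: Amine-mediated soft enolisation and O-silylation of the enone (silyl enol ether formation) gives the 2-silyloxydiene; no stereocentre is formed.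

**Step 2**
Reactants: 3 2-methoxy-5-methyl-1,4-benzoquinone; 2 2-(triisopropylsilyloxy)buta-1,3-diene
Product: 4 cis-2-methoxy-4a-methyl-7-(triisopropylsilyloxy)-4a,5,8,8a-tetrahydronaphthalene-1,4-dione (cis-fused adduct; C1–CH3 and C6–H on the same face)
Conditions: oxazaborolidine from (R)-α,α-diphenylprolinol and tris(2-methylphenyl)boroxine (20 mol%), HNTf2 (18 mol%), CH2Cl2, −78 °C
Reagents that add atoms: none
Why: This is a Lewis-acid-catalysed normal-demand Diels–Alder reaction (closest known type: oxazaborolidinium-catalysed cycloadditions of 2-substituted benzoquinones with 2-silyloxybutadienes), in which the protonated oxazaborolidine binds the more basic vinylogous-ester carbonyl (C2=O) and the diene adds in a concerted, asynchronous [4+2] across the methyl-bearing C1=C6 bond. Ring B (C1, C1′, C2′, C10, C9, C6) closes by suprafacial addition on both partners, forming C1–C1′ and C6–C9, so the new six-membered ring is cis-fused. Quaternary C1 is set by the catalyst, which shields one face of the bound quinone; C6 follows from the cis addition and is formed as the epimer that step 3 inverts. Site selectivity is needed and comes from the methoxy group, which turns C3=C4 into an unreactive vinylogous ester. Regioselectivity is needed and comes from coordination at C2=O, which makes C6 the electrophilic β-carbon that bonds to the nucleophilic CH2 terminus next to the silyloxy carbon, so the enol ether ends at C10.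

**Step 3**
Reactants: 4 cis-fused adduct
Product: 5 trans-2-methoxy-4a-methyl-7-(triisopropylsilyloxy)-4a,5,8,8a-tetrahydronaphthalene-1,4-dione (C6 epimer of 4)
Conditions: NaOMe (0.1 equiv), MeOH–THF, 0 °C; AcOH quench; recovered 4 resubmitted
Reagents that add atoms: none
Why: Base-mediated epimerisation through the enolate of the C5 ketone should move C6 to the trans-fused (thermodynamic) configuration; quaternary C1 blocks aromatisation and methoxide exchange at C4 is degenerate.

**Step 4**
Reactants: 5 trans-fused methoxy enedione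
Product: 7 trans-4a-methyl-7-(triisopropylsilyloxy)-2,3,4a,5,8,8a-hexahydronaphthalene-1,4-dione, via 4-methoxy-1,4-dione 6 (not isolated)
Conditions: SmI2 (4.5 equiv), THF–MeOH, −78 °C; aq. NH4Cl
Reagents that add atoms: none
Why: Divalent samarium reduces the ene-dione to the 2-methoxy-1,4-dione and then cleaves the C4–OMe bond α to the C5 ketone (reductive cleavage of an α-alkoxy ketone); the silyl enol ether and the ring fusion should be untouched at −78 °C.

**Step 5**
Reactants: 7 trans-fused 1,4-dione silyl enol ether
Product: 10 γ-lactone diol (C10 carboxyl lactonised onto the C5 hydroxyl; free C2 and C2′ hydroxyls), via methoxy hydroperoxide silyl ester 8 (not isolated), via trihydroxy acid 9 (not isolated)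
Conditions: O3, CH2Cl2–MeOH, −78 °C; NaBH4, −78 → 23 °C; 1 M HCl; PPTS (cat.), CH2Cl2
Reagents that add atoms: ozone, [O-][O+]=O
Why: Ozonolysis with reductive work-up cleaves the electron-rich silyl enol ether, the only C=C bond present, to give C2′ as a methanol-trapped carbonyl oxide and C10 as the silyl ester; borohydride then reduces the peroxide, the aldehyde and both ring ketones, and acid closes the γ-lactone between C10 and the C5 hydroxyl, which differentiates the two arms.

**Step 6**
Reactants: 10 γ-lactone diol
Product: 11 C2′ tert-butyldiphenylsilyl ether of 10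
Conditions: t-BuPh2SiCl, imidazole, CH2Cl2, 0 °C
Reagents that add atoms: tert-butyl(chloro)diphenylsilane, CC(C)(C)[Si](Cl)(c1ccccc1)c1ccccc1
Why: Silyl ether protection should take the primary C2′ hydroxyl selectively over the hindered secondary C2 hydroxyl next to the quaternary carbon.

**Step 7**
Reactants: 11 silyl ether lactone
Product: 12 triol (C10 primary, C5 and C2 secondary hydroxyls; C2′ silyl ether)
Conditions: LiAlH4, THF, 0 °C; aq. potassium sodium tartrate
Reagents that add atoms: none
Why: Hydride reduction of the lactone (ester reduction) releases the primary C10 alcohol and the C5 carbinol; the silyl ether is stable.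

**Step 8**
Reactants: 12 triol
Product: 13 C10 2-(diethoxyphosphoryl)propanoate of 12
Conditions: 2-(diethoxyphosphoryl)propanoic acid (1.05 equiv), EDC·HCl, DMAP (cat.), CH2Cl2, −20 → 0 °C
Reagents that add atoms: 2-(diethoxyphosphoryl)propanoic acid, CCOP(=O)(OCC)C(C)C(=O)O
Why: Carbodiimide (Steglich) esterification should acylate the unhindered primary C10 hydroxyl ahead of the two secondary ring hydroxyls and so installs the olefination tether.

**Step 9**
Reactants: 13 phosphonate ester diol
Product: 14 2,5-diketone phosphonate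
Conditions: Dess–Martin periodinane (3 equiv), CH2Cl2, 0 → 23 °C
Reagents that add atoms: none
Why: Dess–Martin oxidation returns both secondary carbinols to ketones under near-neutral conditions, so C6 (α to the C5 ketone) should keep its configuration.

**Step 10**
Reactants: 14 2,5-diketone phosphonate
Product: 15 bicyclic α,β-unsaturated seven-membered lactone (C5=C7(CH3)–C8(=O)–O–C10) with the C2 ketone
Conditions: LiCl, DBU, MeCN (0.005 M), 23 → 45 °C
Reagents that add atoms: none
Why: In this intramolecular Horner–Wadsworth–Emmons olefination the phosphonate anion can reach only the C5 ketone (seven-membered ring; C2 would need an eight-membered ring), and because C5=C7 becomes a ring cis-alkene the C8 carbonyl must lie cis to C6, which sets the tetrasubstituted alkene geometry.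

**Step 11**
Reactants: 15 lactone ketone
Product: 16 C2 exo-methylene lactone
Conditions: Zn, CH2Br2, TiCl4, THF–CH2Cl2, 0 → 23 °C
Reagents that add atoms: dibromomethane, BrCBr
Why: Takai–Lombardo methylenation converts the hindered, enolisable C2 ketone into the methylene without base, so the lactone and C6 are not disturbed.

**Step 12**
Reactants: 16 exo-methylene lactone
Product: 17 C2-methyl lactone (C2–CH3 trans to C1–CH3, cis to the C1′ chain)
Conditions: Mn(dpm)3 (10 mol%), PhSiH3, t-BuOOH, i-PrOH, 23 °C
Reagents that add atoms: none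
Why: In this metal-hydride hydrogen-atom-transfer hydrogenation (Mukaiyama type) H• adds to the terminal CH2 and the tertiary C2 radical should take hydrogen axially, anti to the axial C1′ chain; this gives the equatorial methyl, which is also the thermodynamic epimer because the lactone holds C9 axial and the other epimer would be 1,3-syn-axial to it, while the tetrasubstituted conjugated alkene reacts far more slowly.

**Step 13**
Reactants: 17 silyl ether
Product: 18 C2′ primary alcohol
Conditions: Bu4NF, AcOH, THF, 0 → 23 °C
Reagents that add atoms: none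
Why: Fluoride desilylation, buffered with acetic acid so that the lactone is not opened.

**Step 14**
Reactants: 18 primary alcohol
Product: 19 C2′ primary iodide
Conditions: I2, PPh3, imidazole, CH2Cl2, 0 °C
Reagents that add atoms: iodine, II
Why: Appel-type iodination proceeds by SN2 displacement of the oxyphosphonium at C2′, which is not neopentylic.

**Step 15**
Reactants: 20 prop-2-yn-1-ol
Product: 22 (E)-3-iodo-2-methylprop-2-en-1-ol, via alkenylalane 21 (not isolated)
Conditions: Me3Al (3 equiv), Cp2ZrCl2 (0.25 equiv), CH2Cl2, 0 → 23 °C; I2, THF, −30 → 0 °C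
Reagents that add atoms: trimethylaluminium, C[Al](C)C; iodine, II
Why: Zirconium-catalysed syn-carboalumination (Negishi carboalumination) puts methyl on the internal carbon and aluminium on the terminus, and iodinolysis with retention gives the E-iodoalkene.

**Step 16**
Reactants: 22 (E)-3-iodo-2-methylprop-2-en-1-ol
Product: 23 tert-butyldimethylsilyl ether of 22
Conditions: t-BuMe2SiCl, imidazole, CH2Cl2, 0 → 23 °C
Reagents that add atoms: tert-butyl(chloro)dimethylsilane, CC(C)(C)[Si](C)(C)Cl
Why: Standard silyl ether protection of the primary allylic alcohol.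

**Step 17**
Reactants: 19 primary iodide; 23 alkenyl iodide silyl ether
Product: 25 lactone carrying the (E)-C1′–C5′ chain with C5′ silyl ether, via alkylzinc iodide 24 (not isolated)
Conditions: Zn dust, LiCl, THF, 40 °C; then 23, PdCl2(dppf) (5 mol%), THF, 23 → 45 °C
Reagents that add atoms: none
Why: Zinc inserts into the primary C–I bond and the alkylzinc couples with the alkenyl iodide under zerovalent palladium catalysis with retention of the E geometry (sp3–sp2 Negishi coupling); the lactone tolerates the organozinc.

**Step 18**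
Reactants: 25 silyl ether
Product: 26 C5′ allylic alcohol
Conditions: Bu4NF, AcOH, THF, 0 → 23 °C
Reagents that add atoms: none
Why: Fluoride desilylation of the allylic silyl ether; the lactone survives under buffering.

**Step 19**
Reactants: 26 allylic alcohol
Product: 27 C5′ allylic chloride
Conditions: PPh3, CCl4, 60 °C
Reagents that add atoms: carbon tetrachloride, ClC(Cl)(Cl)Cl
Why: Appel chlorination replaces the primary allylic hydroxyl by SN2 attack on the oxyphosphonium, without allylic transposition or loss of the E geometry.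

**Step 20**
Reactants: 28 (S)-citronellal
Product: 30 (3S)-3,7-dimethyl-2-(phenylaminooxy)oct-6-en-1-ol, via 2-aminooxy aldehyde 29 (not isolated)
Conditions: PhNO, L-proline (10 mol%), CHCl3, 4 °C; NaBH4, EtOH, 0 °C
Reagents that add atoms: nitrosobenzene, O=Nc1ccccc1
Why: Proline-catalysed α-aminoxylation (enamine attack on the nitroso oxygen) followed by in situ borohydride reduction gives the stable aminooxy alcohol; the new C2 centre is excised in step 22 and C3 is not touched.

**Step 21**
Reactants: 30 aminooxy alcohol
Product: 31 (3S)-3,7-dimethyloct-6-ene-1,2-diol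
Conditions: Zn, AcOH–THF, 23 °C
Reagents that add atoms: none
Why: Zinc in acetic acid reduces the N–O bond (reductive N–O cleavage) and leaves the trisubstituted alkene alone.

**Step 22**
Reactants: 31 1,2-diol
Product: 32 (S)-2,6-dimethylhept-5-enal
Conditions: NaIO4, THF–H2O, 0 → 23 °C
Reagents that add atoms: none
Why: Periodate glycol cleavage removes C1 as formaldehyde under neutral conditions that should not epimerise the α-methyl aldehyde.

**Step 23**
Reactants: 32 (S)-2,6-dimethylhept-5-enal
Product: 33 (S,E)-1-iodo-3,7-dimethylocta-1,6-diene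
Conditions: CrCl2 (6 equiv), CHI3 (2 equiv), THF–dioxane, 0 → 23 °C
Reagents that add atoms: iodoform, IC(I)I
Why: Takai olefination (geminal dichromium addition and elimination) gives the E-iodoalkene under non-basic conditions that preserve the adjacent stereocentre.

**Step 24**
Reactants: 33 alkenyl iodide; 27 allylic chloride
Product: 36 lactone carrying the complete (3′E,6′E,8′S) side chain, via alkenyllithium 34 (not isolated), via alkenylzinc chloride 35 (not isolated)
Conditions: 33 (1.5 equiv), t-BuLi (2 equiv per 33), Et2O, −78 °C; ZnCl2, THF, −78 → 0 °C; then 27, Pd(PPh3)4 (5 mol%), THF, 0 → 23 °C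
Reagents that add atoms: none
Why: Iodine–lithium exchange with retention, transmetalation to zinc and zerovalent-palladium-catalysed coupling at the primary terminus of the syn π-allyl complex (allyl–alkenyl Negishi coupling) should give the skipped diene with both alkene geometries kept; the lactone is inert to the organozinc.

**Step 25**
Reactants: 36 lactone with full side chain
Product: 37 diol (C8 allylic alcohol and C10 primary alcohol)
Conditions: i-Bu2AlH (3.5 equiv), CH2Cl2, −78 → 0 °C; aq. potassium sodium tartrate
Reagents that add atoms: none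
Why: Aluminium hydride reduction of the conjugated lactone by 1,2-addition opens it to the allylic and the saturated primary alcohol.

**Step 26**
Reactants: 37 diol
Product: 38 dialdehyde (C8 enal and C10 aldehyde)
Conditions: Dess–Martin periodinane (2.5 equiv), CH2Cl2, 0 → 23 °C
Reagents that add atoms: none
Why: Dess–Martin oxidation converts both primary alcohols to aldehydes under mild conditions that should not isomerise the tetrasubstituted enal.

**Step 27**
Reactants: 38 dialdehyde
Product: 39 C8 enal with C10=C11 terminal alkene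
Conditions: Ph3PCH3Br (1.1 equiv), KN(SiMe3)2 (1.05 equiv), THF, −78 → −40 °C
Reagents that add atoms: methyltriphenylphosphonium bromide, C[P+](c1ccccc1)(c1ccccc1)c1ccccc1.[Br-]
Why: Wittig methylenation with one equivalent of ylide at low temperature should select the unhindered aliphatic C10 aldehyde over the conjugated, α-methyl-β,β-disubstituted C8 enal.

**Step 28**
Reactants: 39 enal with terminal alkene
Product: 41 target CNP0327981.1, via bis(9-BBN) adduct 40 (not isolated)
Conditions: 9-BBN (3 equiv), THF, 0 → 23 °C; NaOH, H2O2, 0 °C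
Reagents that add atoms: hydrogen peroxide, OO
Why: 9-BBN reduces the enal by 1,2-addition and hydroborates the monosubstituted C10=C11 alkene at its terminus much faster than the di-, tri- and tetrasubstituted alkenes, and alkaline peroxide then releases both primary alcohols (hydroboration–oxidation).

**Compound list**
1 | methyl vinyl ketone | CC(=O)C=C | starting material
2 | 2-(triisopropylsilyloxy)buta-1,3-diene | C=CC(=C)O[Si](C(C)C)(C(C)C)C(C)C | intermediate
3 | 2-methoxy-5-methyl-1,4-benzoquinone | COC1=CC(=O)C(C)=CC1=O | starting material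
4 | cis-fused Diels–Alder adduct (C1–CH3 and C6–H cis) | COC1=CC(=O)[C@@]2(C)CC=C(O[Si](C(C)C)(C(C)C)C(C)C)C[C@H]2C1=O | intermediate
5 | trans-fused adduct (C6 epimer of 4) | COC1=CC(=O)[C@@]2(C)CC=C(O[Si](C(C)C)(C(C)C)C(C)C)C[C@@H]2C1=O | intermediate
6 | trans-fused 4-methoxy-1,4-dione, C4 epimers (not isolated) | COC1CC(=O)[C@@]2(C)CC=C(O[Si](C(C)C)(C(C)C)C(C)C)C[C@@H]2C1=O | intermediate
7 | trans-fused 1,4-dione silyl enol ether | C1CC(=O)[C@@]2(C)CC=C(O[Si](C(C)C)(C(C)C)C(C)C)C[C@@H]2C1=O | intermediate
8 | ring-opened 2,5-diketone with C2′ as CH(OMe)OOH and C10 as triisopropylsilyl ester (not isolated) | COC(OO)C[C@]1(C)C(=O)CCC(=O)[C@H]1CC(=O)O[Si](C(C)C)(C(C)C)C(C)C | intermediate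
9 | trihydroxy acid, C2/C5 carbinol epimers (not isolated) | OCC[C@]1(C)C(O)CCC(O)[C@H]1CC(=O)O | intermediate
10 | γ-lactone diol (C10 acyl on C5–O; free C2 and C2′ OH), carbinol epimers | OCC[C@]1(C)C(O)CCC2[C@H]1CC(=O)O2 | intermediate
11 | C2′ tert-butyldiphenylsilyl ether of 10 | CC(C)(C)[Si](c1ccccc1)(c1ccccc1)OCC[C@]1(C)C(O)CCC2[C@H]1CC(=O)O2 | intermediate
12 | triol (C2, C5, C10 OH; C2′ silyl ether) | CC(C)(C)[Si](c1ccccc1)(c1ccccc1)OCC[C@]1(C)C(O)CCC(O)[C@H]1CCO | intermediate
13 | C10 2-(diethoxyphosphoryl)propanoate of 12 | CC(C)(C)[Si](c1ccccc1)(c1ccccc1)OCC[C@]1(C)C(O)CCC(O)[C@H]1CCOC(=O)C(C)P(=O)(OCC)OCC | intermediate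
14 | 2,5-diketone phosphonate | CC(C)(C)[Si](c1ccccc1)(c1ccccc1)OCC[C@]1(C)C(=O)CCC(=O)[C@H]1CCOC(=O)C(C)P(=O)(OCC)OCC | intermediate
15 | bicyclic unsaturated seven-membered lactone with C2 ketone | CC(C)(C)[Si](c1ccccc1)(c1ccccc1)OCC[C@]1(C)C(=O)CC/C2=C(\C)C(=O)OCC[C@@H]12 | intermediate
16 | C2 exo-methylene lactone | CC(C)(C)[Si](c1ccccc1)(c1ccccc1)OCC[C@]1(C)C(=C)CC/C2=C(\C)C(=O)OCC[C@@H]12 | intermediate
17 | C2-methyl lactone, C2′ silyl ether | CC(C)(C)[Si](c1ccccc1)(c1ccccc1)OCC[C@]1(C)[C@H](C)CC/C2=C(\C)C(=O)OCC[C@@H]12 | intermediate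
18 | C2-methyl lactone, C2′ alcohol | OCC[C@]1(C)[C@H](C)CC/C2=C(\C)C(=O)OCC[C@@H]12 | intermediate
19 | C2-methyl lactone, C2′ iodide | ICC[C@]1(C)[C@H](C)CC/C2=C(\C)C(=O)OCC[C@@H]12 | intermediate
20 | prop-2-yn-1-ol | C#CCO | starting material
21 | (E)-alkenyl dimethylalane O-dimethylaluminium alkoxide (not isolated) | C[Al](C)OC/C(C)=C/[Al](C)C | intermediate
22 | (E)-3-iodo-2-methylprop-2-en-1-ol | OC/C(C)=C/I | intermediate
23 | (E)-tert-butyl[(3-iodo-2-methylprop-2-en-1-yl)oxy]dimethylsilane | CC(C)(C)[Si](C)(C)OC/C(C)=C/I | intermediate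
24 | C2′ alkylzinc iodide of the lactone (not isolated) | I[Zn]CC[C@]1(C)[C@H](C)CC/C2=C(\C)C(=O)OCC[C@@H]12 | intermediate
25 | lactone with (E)-C1′–C5′ chain, C5′ silyl ether | CC(C)(C)[Si](C)(C)OC/C(C)=C/CC[C@]1(C)[C@H](C)CC/C2=C(\C)C(=O)OCC[C@@H]12 | intermediate
26 | lactone with (E)-C1′–C5′ chain, C5′ alcohol | OC/C(C)=C/CC[C@]1(C)[C@H](C)CC/C2=C(\C)C(=O)OCC[C@@H]12 | intermediate
27 | lactone with (E)-C1′–C5′ chain, C5′ chloride | ClC/C(C)=C/CC[C@]1(C)[C@H](C)CC/C2=C(\C)C(=O)OCC[C@@H]12 | intermediate
28 | (S)-citronellal | CC(C)=CCC[C@H](C)CC=O | starting material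
29 | (3S)-3,7-dimethyl-2-(phenylaminooxy)oct-6-enal (not isolated) | CC(C)=CCC[C@H](C)C(ONc1ccccc1)C=O | intermediate
30 | (3S)-3,7-dimethyl-2-(phenylaminooxy)oct-6-en-1-ol | CC(C)=CCC[C@H](C)C(CO)ONc1ccccc1 | intermediate
31 | (3S)-3,7-dimethyloct-6-ene-1,2-diol | CC(C)=CCC[C@H](C)C(O)CO | intermediate
32 | (S)-2,6-dimethylhept-5-enal | CC(C)=CCC[C@H](C)C=O | intermediate
33 | (S,E)-1-iodo-3,7-dimethylocta-1,6-diene | CC(C)=CCC[C@H](C)/C=C/I | intermediate
34 | (S,E)-alkenyllithium from 33 (not isolated) | CC(C)=CCC[C@H](C)/C=C/[Li] | intermediate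
35 | (S,E)-alkenylzinc chloride (not isolated) | CC(C)=CCC[C@H](C)/C=C/[Zn]Cl | intermediate
36 | lactone with complete (3′E,6′E,8′S) side chain | CC(C)=CCC[C@H](C)/C=C/C/C(C)=C/CC[C@]1(C)[C@H](C)CC/C2=C(\C)C(=O)OCC[C@@H]12 | intermediate
37 | diol (C8–OH, C10–OH) | CC(C)=CCC[C@H](C)/C=C/C/C(C)=C/CC[C@]1(C)[C@H](C)CC/C(=C(\C)CO)[C@H]1CCO | intermediate
38 | dialdehyde (C8 enal, C10 aldehyde) | CC(C)=CCC[C@H](C)/C=C/C/C(C)=C/CC[C@]1(C)[C@H](C)CC/C(=C(\C)C=O)[C@H]1CC=O | intermediate
39 | C8 enal with C10=C11 alkene | CC(C)=CCC[C@H](C)/C=C/C/C(C)=C/CC[C@]1(C)[C@H](C)CC/C(=C(\C)C=O)[C@H]1CC=C | intermediate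
40 | C8 O-borinate and C11 B-alkyl bis(9-BBN) adduct (not isolated) | CC(C)=CCC[C@H](C)/C=C/C/C(C)=C/CC[C@]1(C)[C@H](C)CC/C(=C(\C)COB2C3CCCC2CCC3)[C@H]1CCCB1C2CCCC1CCC2 | intermediate
41 | CNP0327981.1 (1R,2R,6S; C5=C7 Z; 3′E,6′E,8′S in the locants used here) | CC(C)=CCC[C@H](C)/C=C/C/C(C)=C/CC[C@]1(C)[C@H](C)CC/C(=C(\C)CO)[C@H]1CCCO | target

**Step count and risks**
Total: 28 steps. Longest linear sequence: 22 steps (steps 1–14, 17–19, 24–28); side branches are steps 15–16 and 20–23.

Most likely to fail:

1. Step 10. The seven-membered ring may close slowly at the hindered ketone, so that C6 epimerises or oligomers form before olefination. The fallback makes the same alkene by ring-closing metathesis and runs from 12 to 16. Triol 12 would be acylated at the primary hydroxyl with methacryloyl chloride (Et3N, CH2Cl2, −20 °C) to the methacrylate diol F1. Dess–Martin oxidation would give the diketone methacrylate F2, and CH2Br2/Zn/TiCl4 at both ketones would give the bis(exo-methylene) methacrylate F3, in which C6 can no longer epimerise. A second-generation Hoveyda–Grubbs catalyst in hot toluene at high dilution should then join the C5 methylene to the methacrylate (the C2 methylene would need an eight-membered ring) and give 16 with the same ring-enforced geometry.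

2. Step 12. Hydrogen delivery to the C2 radical may be poorly face-selective, or the conjugated lactone may be reduced in competition. The fallback sets C2 by equilibration and runs from 16 to 17. Hydroboration of 16 with 9-BBN and oxidation with NaBO3 would give the C2 hydroxymethyl compound F4 as an epimer mixture. Dess–Martin oxidation followed by DBU would give the C2 aldehyde F5 as the equatorial, thermodynamic epimer (the other is syn-axial to C9). Condensation with TsNHNH2 would give the tosylhydrazone F6, and catecholborane then NaOAc would reduce it to the methyl group of 17.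

3. Step 27. The ylide may not discriminate the two aldehydes, or the enal may lose its geometry under the basic conditions. The fallback differentiates the termini before reduction and runs from 36 to 39. Lactone 36 would be opened with MeNH(OMe)·HCl/Me3Al to the hydroxy Weinreb amide F7, oxidised with Dess–Martin periodinane to the aldehyde amide F8, methylenated with Ph3P=CH2 (the amide is inert) to the alkene amide F9, and reduced with i-Bu2AlH at −78 °C to the enal 39.

**Further compounds**
F1 | step 10 | C10 methacrylate of triol 12 | CC(C)(C)[Si](c1ccccc1)(c1ccccc1)OCC[C@]1(C)C(O)CCC(O)[C@H]1CCOC(=O)C(C)=C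
F2 | step 10 | 2,5-diketone methacrylate | CC(C)(C)[Si](c1ccccc1)(c1ccccc1)OCC[C@]1(C)C(=O)CCC(=O)[C@H]1CCOC(=O)C(C)=C
F3 | step 10 | 2,5-bis(exo-methylene) methacrylate | CC(C)(C)[Si](c1ccccc1)(c1ccccc1)OCC[C@]1(C)C(=C)CCC(=C)[C@H]1CCOC(=O)C(C)=C
F4 | step 12 | C2 hydroxymethyl lactone (C2 epimers) | CC(C)(C)[Si](c1ccccc1)(c1ccccc1)OCC[C@]1(C)C(CO)CC/C2=C(\C)C(=O)OCC[C@@H]12
F5 | step 12 | C2 formyl lactone (equatorial epimer) | CC(C)(C)[Si](c1ccccc1)(c1ccccc1)OCC[C@]1(C)[C@H](C=O)CC/C2=C(\C)C(=O)OCC[C@@H]12
F6 | step 12 | C2 formyl tosylhydrazone | CC(C)(C)[Si](c1ccccc1)(c1ccccc1)OCC[C@]1(C)[C@H](C=NNS(=O)(=O)c3ccc(C)cc3)CC/C2=C(\C)C(=O)OCC[C@@H]12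
F7 | step 27 | C8 Weinreb amide with C10 alcohol | CC(C)=CCC[C@H](C)/C=C/C/C(C)=C/CC[C@]1(C)[C@H](C)CC/C(=C(\C)C(=O)N(C)OC)[C@H]1CCO
F8 | step 27 | C8 Weinreb amide with C10 aldehyde | CC(C)=CCC[C@H](C)/C=C/C/C(C)=C/CC[C@]1(C)[C@H](C)CC/C(=C(\C)C(=O)N(C)OC)[C@H]1CC=O
F9 | step 27 | C8 Weinreb amide with C10=C11 alkene | CC(C)=CCC[C@H](C)/C=C/C/C(C)=C/CC[C@]1(C)[C@H](C)CC/C(=C(\C)C(=O)N(C)OC)[C@H]1CC=C
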